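**Retrosynthetic overview**
1. Target ⇒ (ring C6–O bond) a (6Z)-homoallylic C9 alcohol already carrying the C10 stearate. Hydroxyl-directed epoxidation of C6=C7 and 5-endo closure by O9 form the oxolane, the only ring, in the last step.
2. Homoallylic alcohol ⇒ (C7–C8 bond) a (Z)-hept-1-enyl cuprate plus a terminal epoxide with the stearate on the neighbouring carbon.
3. Epoxy stearate ⇒ (C9–O bond, key step) an allylic stearate, by an iodonium-triggered relay in which the ester carbonyl oxygen becomes the epoxide (later ring) oxygen and the acyl group returns to O10.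
4. Allylic stearate ⇒ dec-9-enal + vinylzinc (asymmetric addition sets C10) + stearoyl chloride.

Assumption: locants follow the nonadecane chain of the target (C1 = CH3 of the pentyl group, C19 = vinyl CH2); the target is the 10-O-octadecanoate of (6S,7S,9R,10R)-6,9-epoxynonadec-18-ene-7,10-diol.

**Route**

Step 1
Reactants: 1 dec-9-enal; 2 vinylmagnesium bromide; 3 octadecanoyl chloride
Product: 6 (3R)-dodeca-1,11-dien-3-yl octadecanoate, via divinylzinc 4 (not isolated), via zinc alkoxide 5 (not isolated)
Conditions: 2, ZnCl2, Et2O, then 1,4-dioxane (MgX2 filtered off); (2S)-(−)-3-exo-morpholinoisoborneol (5 mol %), toluene, 0 °C, add 1; then 3, DMAP (cat.), 0 °C → rt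
Reagents that add atoms: none
Why: amino-alcohol-catalysed enantioselective vinylzinc addition to the aldehyde (Si-face vinyl transfer) sets C10 as R, and the zinc alkoxide is O-acylated in the same flask, so the stearate is in place from the first step.

Step 2
Reactants: 6
Product: 10 (1R)-1-[(2R)-oxiran-2-yl]dec-9-en-1-yl octadecanoate, via dioxolanylium ion 7 (not isolated), via iodohydrin stearate 8 (not isolated), via isomeric iodohydrin stearate 9 (not isolated)
Conditions: N-iodosuccinimide (1.1 equiv), Me3SiOTf (0.2 equiv), CH2Cl2, −40 → 0 °C; then K2CO3, MeCN/H2O, 0 °C → rt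
Reagents that add atoms: water, O
Why: Proposed new method: stearate-relayed iodo-oxygenation, in which the iodonium ion of the allylic C8=C9 bond forms reversibly and the ester carbonyl oxygen closes 5-exo onto C9 to give the trans-4,5-disubstituted 1,3-dioxolan-2-ylium ion (favoured by allylic strain and on equilibration), fixing C9 as R relative to C10; aqueous carbonate then hydrolyses the cation at C2 to the iodohydrin monoesters, the C9 alkoxide displaces iodide at C8, and any acyl group on O9 shifts back to O10, so the former carbonyl oxygen ends as the epoxide oxygen with the stearate restored on C10; the isolated C18=C19 alkene also forms an iodonium ion reversibly but has no internal nucleophile to trap it in the anhydrous first stage; the closest known reaction types are the iodocarbonate cyclisation of allylic tert-butyl carbonates followed by base (threo epoxy alcohols) and Woodward–Prévost acyloxonium chemistry, neither of which returns the acyl group to its original oxygen.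

Step 3
Reactants: 10; 11 pentyllithium; 12 acetylene
Product: 15 (6Z,9R,10R)-9-hydroxynonadeca-6,18-dien-10-yl octadecanoate, via lithium dipentylcuprate 13 (not isolated), via lithium di[(Z)-hept-1-enyl]cuprate 14 (not isolated)
Conditions: 11 (2 equiv per Cu), CuBr·SMe2, Et2O, −40 °C; 12, −50 → −25 °C; then 10, BF3·OEt2 (1.2 equiv), −78 °C; aq NH4Cl at −78 °C
Reagents that add atoms: none
Why: syn-carbocupration of acetylene gives the (Z)-alkenyl cuprate stereospecifically, and BF3-assisted SN2 epoxide opening at the unsubstituted carbon C8 leaves C9 (R) untouched while the boron-bound alkoxide cannot shift the neighbouring acyl group.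

Step 4
Reactants: 15
Product: 17 (6S,7S,9R,10R)-6,9-epoxy-7-hydroxynonadec-18-en-10-yl octadecanoate, via epoxy alcohol 16 (not isolated)
Conditions: VO(acac)2 (5 mol %), t-BuOOH (1.5 equiv, decane), CH2Cl2, 0 °C → rt; then PPTS (10 mol %)
Reagents that add atoms: tert-butyl hydroperoxide, CC(C)(C)OO
Why: hydroxyl-directed vanadium-catalysed epoxidation of the (Z)-homoallylic alcohol through a chair vanadate transition state (C10 branch equatorial) places the epoxide oxygen syn to the C9 hydroxyl (6R,7S), and 5-endo anti opening at C6 by that hydroxyl inverts C6, giving the 6S,7S,9R oxolane (pentyl and OH cis, 2,5-trans); the remote vinyl group has no directing hydroxyl and is not epoxidised.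

**Compound list**

1 | dec-9-enal | C=CCCCCCCCC=O | starting material
2 | vinylmagnesium bromide | C=C[Mg]Br | starting material
3 | octadecanoyl chloride (stearoyl chloride) | CCCCCCCCCCCCCCCCCC(=O)Cl | starting material
4 | divinylzinc | C=C[Zn]C=C | intermediate (not isolated)
5 | ethenylzinc (3R)-dodeca-1,11-dien-3-olate | C=CCCCCCCC[C@@H](O[Zn]C=C)C=C | intermediate (not isolated)
6 | (3R)-dodeca-1,11-dien-3-yl octadecanoate | C=CCCCCCCC[C@@H](OC(=O)CCCCCCCCCCCCCCCCC)C=C | intermediate
7 | (4S,5R)-2-heptadecyl-4-(iodomethyl)-5-(non-8-en-1-yl)-1,3-dioxolan-2-ylium (trans) | CCCCCCCCCCCCCCCCCC1=[O+][C@H](CI)[C@@H](CCCCCCCC=C)O1 | intermediate (not isolated)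
8 | (2S,3R)-2-hydroxy-1-iodododec-11-en-3-yl octadecanoate | C=CCCCCCCC[C@@H](OC(=O)CCCCCCCCCCCCCCCCC)[C@H](O)CI | intermediate (not isolated)
9 | (2S,3R)-3-hydroxy-1-iodododec-11-en-2-yl octadecanoate | C=CCCCCCCC[C@@H](O)[C@@H](CI)OC(=O)CCCCCCCCCCCCCCCCC | intermediate (not isolated)
10 | (1R)-1-[(2R)-oxiran-2-yl]dec-9-en-1-yl octadecanoate | C=CCCCCCCC[C@@H](OC(=O)CCCCCCCCCCCCCCCCC)[C@H]1CO1 | intermediate
11 | pentyllithium | [Li]CCCCC | starting material
12 | acetylene | C#C | starting material
13 | lithium dipentylcuprate | [Li+].CCCCC[Cu-]CCCCC | intermediate (not isolated)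
14 | lithium di[(Z)-hept-1-enyl]cuprate | [Li+].CCCCC/C=C\[Cu-]/C=C\CCCCC | intermediate (not isolated)
15 | (6Z,9R,10R)-9-hydroxynonadeca-6,18-dien-10-yl octadecanoate | C=CCCCCCCC[C@@H](OC(=O)CCCCCCCCCCCCCCCCC)[C@H](O)C/C=C\CCCCC | intermediate
16 | (6R,7S,9R,10R)-6,7-epoxy-9-hydroxynonadec-18-en-10-yl octadecanoate | C=CCCCCCCC[C@@H](OC(=O)CCCCCCCCCCCCCCCCC)[C@H](O)C[C@@H]1O[C@@H]1CCCCC | intermediate (not isolated)
17 | (6S,7S,9R,10R)-6,9-epoxy-7-hydroxynonadec-18-en-10-yl octadecanoate, i.e. (1R)-1-[(2R,4S,5S)-4-hydroxy-5-pentyloxolan-2-yl]dec-9-en-1-yl octadecanoate | C=CCCCCCCC[C@@H](OC(=O)CCCCCCCCCCCCCCCCC)[C@H]1C[C@H](O)[C@H](CCCCC)O1 | target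

**Totals**

Total step count: 4. Longest linear sequence: 4 steps (1 → 6 → 10 → 15 → 17).

**Steps most likely to fail**

Step 2 (the new relay). The risks are a low trans/cis ratio of the dioxolanylium ion (cis leads to the erythro epoxide), weak nucleophilicity of the ester carbonyl, and iodination at the remote vinyl group. The fallback uses known chemistry only, sets out from 1 and comes back at 10. Compound 1 with 2 (Et2O, 0 °C) gives racemic dodeca-1,11-dien-3-ol F1. Sharpless kinetic-resolution epoxidation (Ti(OiPr)4, L-(+)-diisopropyl tartrate, t-BuOOH 0.45 equiv, 4 Å sieves, CH2Cl2, −20 °C) converts the fast (S)-enantiomer into the erythro epoxy alcohol (1S)-1-[(2R)-oxiran-2-yl]dec-9-en-1-ol F2. Mitsunobu esterification with octadecanoic acid (PPh3, DIAD, THF, 0 °C) inverts C10 and gives 10.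

Step 1 (asymmetric vinylation with in-flask acylation). The risks are eroded enantioselectivity from residual magnesium salts and incomplete acylation of the zinc alkoxide. The fallback sets out from 1 and comes back at 6. Uncatalysed addition of 2 to 1 followed by 3 in the same flask gives racemic dodeca-1,11-dien-3-yl octadecanoate F3. Lipase-catalysed butanolysis (Novozym 435, n-butanol, hexane, 40 °C, about 52 % conversion) cleaves the (S)-ester (vinyl as the medium group, the alkenyl chain as the large group) and leaves 6, which is separated by chromatography.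

Step 3 (cuprate opening next to an ester). The risks are 1,2-acyl shift in the alkoxide, Lewis-acid-induced ester participation at the epoxide, and sluggish transfer of the alkenyl group. The fallback sets out from 10 and comes back at 15. Lithium hept-1-ynide (hept-1-yne, n-BuLi) with BF3·OEt2 in THF at −78 °C opens the epoxide at C8 to give (9R,10R)-9-hydroxynonadec-18-en-6-yn-10-yl octadecanoate F4. Semihydrogenation over Pd/CaCO3 poisoned with Pb(OAc)2 and quinoline (H2, 1 atm, hexane/EtOAc, stopped at one equivalent) gives the (Z)-alkene 15.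

**Further compounds**

F1 | step 2 | racemic dodeca-1,11-dien-3-ol | C=CCCCCCCCC(O)C=C
F2 | step 2 | (1S)-1-[(2R)-oxiran-2-yl]dec-9-en-1-ol | C=CCCCCCCC[C@H](O)[C@H]1CO1
F3 | step 1 | racemic dodeca-1,11-dien-3-yl octadecanoate | C=CCCCCCCCC(OC(=O)CCCCCCCCCCCCCCCCC)C=C
F4 | step 3 | (9R,10R)-9-hydroxynonadec-18-en-6-yn-10-yl octadecanoate | C=CCCCCCCC[C@@H](OC(=O)CCCCCCCCCCCCCCCCC)[C@H](O)CC#CCCCCC
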